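**Plan**

1. Retrosynthetic cuts, in order: first the C6–C7 sp2–sp2 bond between the dihydroxylated β-ring and the nonaene (ring as enol triflate, chain as a C31 E-alkenylstannane); then C11'=C12' and C11=C12 (two Horner–Wadsworth–Emmons olefinations on the C10 trienedial); last C9'=C10' (olefination of α-ionone).
2. Enabling feature: C6 is the carbonyl-derived carbon of a 2,6,6-trimethylcyclohexenone that is quaternary at C1 and can be deprotonated only at the γ-carbon, so the β-ring enters as a cyclohexa-1,3-dienyl triflate; the OTf group deactivates C5=C6, so osmylation takes only C3=C4 and places the cis-3,4-diol directly on the coupling partner.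
3. Forward order: both carbocycles come ready-made (no ring is formed); C6 stannyl phosphonate + C10 dialdehyde → C16 stannyl aldehyde; ε-ring C15 phosphonate + C16 → C31 stannane; C31 + C9 triflate → C40; desilylation.
4. Stereochemistry: cis C3/C4 from syn-dihydroxylation, absolute sense from a lipase resolution; C3' from CBS reduction (reagent control); C6' from racemic α-ionone by separating the trans (3'R,6'R) from the cis diastereomer after that reduction; E double bonds from syn-hydrostannation, E-selective olefinations and stereoretentive cross-coupling.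

Key step: step 16

Assumption: (±)-α-ionone, 2,6,6-trimethylcyclohex-2-en-1-one, (E)-3-methylpent-2-en-4-yn-1-ol and (2E,4E,6E)-2,7-dimethylocta-2,4,6-trienedial are bought as such; carotenoid numbering (primed = ε-ring half) is used for the target and in step 16, the numbering of each systematic name elsewhere.

**Route**

Step 1
Reactants: 1 2,6,6-trimethylcyclohex-2-en-1-one
Product: 3 2,6,6-trimethylcyclohexa-1,3-dien-1-yl trifluoromethanesulfonate, via lithium dienolate 2 (not isolated)
Conditions: LDA, THF, −78 °C; PhNTf2, −78 °C → rt; aq. NH4Cl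
Reagents that add atoms: N-phenylbis(trifluoromethanesulfonimide), O=S(=O)(N(c1ccccc1)S(=O)(=O)C(F)(F)F)C(F)(F)F
Why: C6 is quaternary, so the amide base can remove only a γ-hydrogen at C4, and the resulting dienolate is sulfonylated on oxygen (enol triflate formation) to give the dienyl triflate with the C3=C4 bond in place.

Step 2
Reactants: 3 2,6,6-trimethylcyclohexa-1,3-dien-1-yl trifluoromethanesulfonate
Product: 4 rac-(3R,4S)-3,4-dihydroxy-2,6,6-trimethylcyclohex-1-en-1-yl trifluoromethanesulfonate (cis-diol, racemate)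
Conditions: OsO4 (cat.), NMO, acetone/H2O, 0 °C → rt
Reagents that add atoms: N-methylmorpholine N-oxide, C[N+]1([O-])CCOCC1; water, O
Why: Catalytic osmium tetroxide syn-dihydroxylation should touch only the disubstituted C3=C4 bond, because the tetrasubstituted C1=C2 bond is hindered and made electron-poor by OTf, and the [3+2] addition delivers both oxygens to one face, which fixes the cis relationship of the two new stereocentres.

Step 3
Reactants: 4 rac-(3R,4S)-3,4-dihydroxy-2,6,6-trimethylcyclohex-1-en-1-yl trifluoromethanesulfonate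
Product: 5 (3R,4S)-3,4-dihydroxy-2,6,6-trimethylcyclohex-1-en-1-yl trifluoromethanesulfonate (the unacylated enantiomer)
Conditions: Burkholderia cepacia lipase (immobilised), vinyl acetate, MTBE, 30 °C, stopped just past half conversion; chromatography
Reagents that add atoms: none
Why: Lipase-catalysed kinetic resolution by transesterification: by the empirical size rule for secondary alcohols the enzyme should acetylate the less hindered C4–OH of the (3S,4R)-enantiomer (carbinol R at C4) and leave the wanted (3R,4S)-diol, whose enantiomeric purity rises as conversion passes the half-way point.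

Step 4
Reactants: 6 (E)-3-methylpent-2-en-4-yn-1-ol
Product: 7 (2E,4E)-3-methyl-5-(tributylstannyl)penta-2,4-dien-1-ol
Conditions: Bu3SnH, PdCl2(PPh3)2 (2 mol%), THF, 0 °C
Reagents that add atoms: tributyltin hydride, CCCC[SnH](CCCC)CCCC
Why: Palladium-catalysed syn-hydrostannation of the terminal alkyne of the conjugated enyne places tin on the terminal carbon and gives the E-alkenylstannane, while the trisubstituted alkene keeps its E geometry.

Step 5
Reactants: 7 (2E,4E)-3-methyl-5-(tributylstannyl)penta-2,4-dien-1-ol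
Product: 8 tributyl[(1E,3E)-5-bromo-3-methylpenta-1,3-dien-1-yl]stannane
Conditions: CBr4, PPh3, 2,6-lutidine, CH2Cl2, −20 → 0 °C
Reagents that add atoms: carbon tetrabromide, BrC(Br)(Br)Br
Why: Appel reaction, in which bromide displaces the oxyphosphonium of the primary allylic alcohol by SN2 under buffered, non-acidic conditions that spare the acid-labile alkenylstannane.

Step 6
Reactants: 8 tributyl[(1E,3E)-5-bromo-3-methylpenta-1,3-dien-1-yl]stannane
Product: 9 diethyl [(2E,4E)-3-methyl-5-(tributylstannyl)penta-2,4-dien-1-yl]phosphonate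
Conditions: P(OEt)3 (neat), 90 °C
Reagents that add atoms: triethyl phosphite, CCOP(OCC)OCC
Why: Michaelis–Arbuzov reaction at the unhindered primary allylic carbon (SN2 by phosphorus, then dealkylation by bromide) gives the dienyl phosphonate without touching the C–Sn bond.

Step 7
Reactants: 9 diethyl [(2E,4E)-3-methyl-5-(tributylstannyl)penta-2,4-dien-1-yl]phosphonate, 10 (2E,4E,6E)-2,7-dimethylocta-2,4,6-trienedial (excess)
Product: 12 (2E,4E,6E,8E,10E,12E)-2,7,11-trimethyl-13-(tributylstannyl)trideca-2,4,6,8,10,12-hexaenal, via sodium phosphonate carbanion 11 (not isolated)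
Conditions: NaHMDS, THF, −78 °C; added to 10 (2.5 equiv), −78 → 0 °C, dark
Reagents that add atoms: none
Why: Horner–Wadsworth–Emmons olefination in which excess dialdehyde and inverse addition should stop the reaction at mono-olefination, the allylic phosphonate anion reacting at its α-carbon to form the new disubstituted double bond with E geometry.

Step 8
Reactants: 13 (±)-α-ionone [(E)-4-(2,6,6-trimethylcyclohex-2-en-1-yl)but-3-en-2-one], 14 triethyl phosphonoacetate
Product: 16 ethyl (2E,4E)-3-methyl-5-(2,6,6-trimethylcyclohex-2-en-1-yl)penta-2,4-dienoate (racemic), via sodium triethyl phosphonoacetate 15 (not isolated)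
Conditions: NaH, THF, 0 °C; then 13, rt → 50 °C; chromatography
Reagents that add atoms: none
Why: Horner–Wadsworth–Emmons olefination of the methyl ketone adds two carbons with the favoured 2E geometry (the minor 2Z isomer is removed by chromatography) under conditions that do not move the ring double bond.

Step 9
Reactants: 16 ethyl (2E,4E)-3-methyl-5-(2,6,6-trimethylcyclohex-2-en-1-yl)penta-2,4-dienoate
Product: 17 ethyl (2E,4E)-3-methyl-5-(2,6,6-trimethyl-4-oxocyclohex-2-en-1-yl)penta-2,4-dienoate (racemic)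
Conditions: t-BuOOH (aq., excess), Rh2(cap)4 (1 mol%), K2CO3, CH2Cl2, rt
Reagents that add atoms: tert-butyl hydroperoxide, CC(C)(C)OO
Why: Rhodium(II)-catalysed allylic oxidation, in which the tert-butylperoxyl radical should abstract the accessible ring allylic hydrogen at C4 and the allyl peroxide collapse to the enone, as in the established oxidation of α-ionone to its 3-oxo derivative.

Step 10
Reactants: 17 ethyl (2E,4E)-3-methyl-5-(2,6,6-trimethyl-4-oxocyclohex-2-en-1-yl)penta-2,4-dienoate
Product: 18 ethyl (2E,4E)-5-[(1R,4R)-4-hydroxy-2,6,6-trimethylcyclohex-2-en-1-yl]-3-methylpenta-2,4-dienoate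
Conditions: (S)-Me-CBS (20 mol%), catecholborane, toluene, −78 °C; aq. NaOH; chromatography
Reagents that add atoms: none
Why: CBS reduction, in which the oxazaborolidine–borane complex binds the enone with the alkenyl arm as the large group and should deliver hydride to one face regardless of the remote C1 centre, so C4 is set R by reagent control and the racemate gives two diastereomers, of which the trans (1R,4R) isomer is separated by chromatography.

Step 11
Reactants: 18 ethyl (2E,4E)-5-[(1R,4R)-4-hydroxy-2,6,6-trimethylcyclohex-2-en-1-yl]-3-methylpenta-2,4-dienoate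
Product: 19 ethyl (2E,4E)-5-[(1R,4R)-4-(tert-butyldimethylsilyloxy)-2,6,6-trimethylcyclohex-2-en-1-yl]-3-methylpenta-2,4-dienoate
Conditions: TBSCl, imidazole, DMF, rt
Reagents that add atoms: tert-butyldimethylsilyl chloride, CC(C)(C)[Si](C)(C)Cl
Why: Standard silylation of the secondary allylic alcohol masks the acid-labile carbinol for the halide, phosphonate and organometallic steps that follow, without touching the stereocentres.

Step 12
Reactants: 19 ethyl (2E,4E)-5-[(1R,4R)-4-(tert-butyldimethylsilyloxy)-2,6,6-trimethylcyclohex-2-en-1-yl]-3-methylpenta-2,4-dienoate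
Product: 20 (2E,4E)-5-[(1R,4R)-4-(tert-butyldimethylsilyloxy)-2,6,6-trimethylcyclohex-2-en-1-yl]-3-methylpenta-2,4-dien-1-ol
Conditions: DIBAL-H, CH2Cl2, −78 °C; Rochelle salt
Reagents that add atoms: none
Why: DIBAL-H reduces the dienoate by 1,2-addition to the primary allylic alcohol at low temperature, leaving the silyl ether and the alkenes untouched.

Step 13
Reactants: 20 (2E,4E)-5-[(1R,4R)-4-(tert-butyldimethylsilyloxy)-2,6,6-trimethylcyclohex-2-en-1-yl]-3-methylpenta-2,4-dien-1-ol
Product: 21 (1R,4R)-1-[(1E,3E)-5-bromo-3-methylpenta-1,3-dien-1-yl]-4-(tert-butyldimethylsilyloxy)-2,6,6-trimethylcyclohex-2-ene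
Conditions: CBr4, PPh3, 2,6-lutidine, CH2Cl2, −20 → 0 °C; used crude
Reagents that add atoms: carbon tetrabromide, BrC(Br)(Br)Br
Why: Appel reaction converts the primary dienylic alcohol into the bromide by SN2 under neutral conditions that should not ionise the allylic silyl ether of the ring.

Step 14
Reactants: 21 (1R,4R)-1-[(1E,3E)-5-bromo-3-methylpenta-1,3-dien-1-yl]-4-(tert-butyldimethylsilyloxy)-2,6,6-trimethylcyclohex-2-ene
Product: 22 diethyl {(2E,4E)-5-[(1R,4R)-4-(tert-butyldimethylsilyloxy)-2,6,6-trimethylcyclohex-2-en-1-yl]-3-methylpenta-2,4-dien-1-yl}phosphonate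
Conditions: P(OEt)3 (neat), 90 °C
Reagents that add atoms: triethyl phosphite, CCOP(OCC)OCC
Why: Michaelis–Arbuzov reaction at the primary allylic terminus gives the C15 phosphonate under neutral conditions, so the C1 stereocentre next to the diene is not exposed to base.

Step 15
Reactants: 22 diethyl {(2E,4E)-5-[(1R,4R)-4-(tert-butyldimethylsilyloxy)-2,6,6-trimethylcyclohex-2-en-1-yl]-3-methylpenta-2,4-dien-1-yl}phosphonate, 12 (2E,4E,6E,8E,10E,12E)-2,7,11-trimethyl-13-(tributylstannyl)trideca-2,4,6,8,10,12-hexaenal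
Product: 24 tributyl{(1E,3E,5E,7E,9E,11E,13E,15E,17E)-18-[(1R,4R)-4-(tert-butyldimethylsilyloxy)-2,6,6-trimethylcyclohex-2-en-1-yl]-3,7,12,16-tetramethyloctadeca-1,3,5,7,9,11,13,15,17-nonaen-1-yl}stannane (C31 stannane), via sodium phosphonate carbanion 23 (not isolated)
Conditions: NaHMDS, THF, −78 °C; then 12, −78 → 0 °C, dark
Reagents that add atoms: none
Why: Horner–Wadsworth–Emmons olefination of the allylic phosphonate anion with the polyenal forms the C11'=C12' bond with E geometry, the alkenylstannane and the silyl ether being inert to the amide base at low temperature.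

Step 16
Reactants: 24 C31 stannane, 5 (3R,4S)-3,4-dihydroxy-2,6,6-trimethylcyclohex-1-en-1-yl trifluoromethanesulfonate
Product: 25 (3S,4R,3'R,6'R)-3'-O-(tert-butyldimethylsilyl)-β,ε-carotene-3,4,3'-triol
Conditions: Pd2(dba)3 (5 mol%), AsPh3 (40 mol%), NMP, 50 °C, degassed, dark
Reagents that add atoms: none
Why: Stille cross-coupling: Pd(0) inserts into the C6–OTf bond of 5, the E-alkenyl group of 24 passes from tin to palladium with retention, and reductive elimination forms the C6–C7 sp2–sp2 bond and completes the conjugated decaene. The closest known reaction type is the coupling of 2,6,6-trimethylcyclohexenyl triflates with di- to tetraenyl stannanes in retinoid chemistry, applied here to a longer stannane and an oxygenated ring. No ring is closed and no stereocentre is formed; the step has to keep the 7E geometry, the eight other chain double bonds and the four existing stereocentres, which the stereoretentive transmetalation and the neutral, base-free medium should secure. Site selectivity rests on 5 offering a single C–O bond that Pd(0) can enter: the free allylic C4–OH and the allylic silyl ether at C3' are not leaving groups for π-allyl formation, and the alkenylpalladium at C6 has no β-hydrogen or β-leaving group (C1 quaternary, C5 sp2). The weakly binding AsPh3 ligand in NMP should speed the slow transmetalation at the hindered C6 centre so that it outruns stannane homocoupling and polyene isomerisation.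

Step 17
Reactants: 25 (3S,4R,3'R,6'R)-3'-O-(tert-butyldimethylsilyl)-β,ε-carotene-3,4,3'-triol
Product: 26 (3S,4R,3'R,6'R)-β,ε-carotene-3,4,3'-triol (CNP0191612.1)
Conditions: TBAF, AcOH (1:1), THF, 0 °C → rt, dark
Reagents that add atoms: none
Why: Fluoride-induced desilylation driven by the Si–F bond, run buffered and non-acidic, which the acid-labile allylic carbinols at C4 and C3' and the polyene should tolerate.

**Compound list**

1 | 2,6,6-trimethylcyclohex-2-en-1-one | CC1=CCCC(C)(C)C1=O | starting material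
2 | lithium 2,6,6-trimethylcyclohexa-1,3-dien-1-olate | [Li+].CC1=C([O-])C(C)(C)CC=C1 | intermediate
3 | 2,6,6-trimethylcyclohexa-1,3-dien-1-yl trifluoromethanesulfonate | CC1=C(OS(=O)(=O)C(F)(F)F)C(C)(C)CC=C1 | intermediate
4 | rac-(3R,4S)-3,4-dihydroxy-2,6,6-trimethylcyclohex-1-en-1-yl trifluoromethanesulfonate (cis, both enantiomers written) | FC(F)(F)S(=O)(=O)OC1=C(C)[C@@H](O)[C@@H](O)CC1(C)C.FC(F)(F)S(=O)(=O)OC1=C(C)[C@H](O)[C@H](O)CC1(C)C | intermediate
5 | (3R,4S)-3,4-dihydroxy-2,6,6-trimethylcyclohex-1-en-1-yl trifluoromethanesulfonate | FC(F)(F)S(=O)(=O)OC1=C(C)[C@@H](O)[C@@H](O)CC1(C)C | intermediate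
6 | (E)-3-methylpent-2-en-4-yn-1-ol | C#C/C(C)=C/CO | starting material
7 | (2E,4E)-3-methyl-5-(tributylstannyl)penta-2,4-dien-1-ol | CCCC[Sn](CCCC)(CCCC)/C=C/C(C)=C/CO | intermediate
8 | tributyl[(1E,3E)-5-bromo-3-methylpenta-1,3-dien-1-yl]stannane | CCCC[Sn](CCCC)(CCCC)/C=C/C(C)=C/CBr | intermediate
9 | diethyl [(2E,4E)-3-methyl-5-(tributylstannyl)penta-2,4-dien-1-yl]phosphonate | CCCC[Sn](CCCC)(CCCC)/C=C/C(C)=C/CP(=O)(OCC)OCC | intermediate
10 | (2E,4E,6E)-2,7-dimethylocta-2,4,6-trienedial | O=C/C(C)=C/C=C/C=C(C)/C=O | starting material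
11 | sodium salt (α-carbanion) of phosphonate 9 | [Na+].CCCC[Sn](CCCC)(CCCC)/C=C/C(C)=C/[CH-]P(=O)(OCC)OCC | intermediate
12 | (2E,4E,6E,8E,10E,12E)-2,7,11-trimethyl-13-(tributylstannyl)trideca-2,4,6,8,10,12-hexaenal | CCCC[Sn](CCCC)(CCCC)/C=C/C(C)=C/C=C/C(C)=C/C=C/C=C(C)/C=O | intermediate
13 | (±)-α-ionone, (E)-4-(2,6,6-trimethylcyclohex-2-en-1-yl)but-3-en-2-one | CC(=O)/C=C/C1C(C)=CCCC1(C)C | starting material
14 | triethyl phosphonoacetate | CCOC(=O)CP(=O)(OCC)OCC | starting material
15 | sodium triethyl phosphonoacetate | [Na+].CCOC(=O)[CH-]P(=O)(OCC)OCC | intermediate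
16 | ethyl (2E,4E)-3-methyl-5-(2,6,6-trimethylcyclohex-2-en-1-yl)penta-2,4-dienoate (racemic) | CCOC(=O)/C=C(C)/C=C/C1C(C)=CCCC1(C)C | intermediate
17 | ethyl (2E,4E)-3-methyl-5-(2,6,6-trimethyl-4-oxocyclohex-2-en-1-yl)penta-2,4-dienoate (racemic) | CCOC(=O)/C=C(C)/C=C/C1C(C)=CC(=O)CC1(C)C | intermediate
18 | ethyl (2E,4E)-5-[(1R,4R)-4-hydroxy-2,6,6-trimethylcyclohex-2-en-1-yl]-3-methylpenta-2,4-dienoate | CC1=C[C@H](O)CC(C)(C)[C@H]1/C=C/C(C)=C/C(=O)OCC | intermediate
19 | ethyl (2E,4E)-5-[(1R,4R)-4-(tert-butyldimethylsilyloxy)-2,6,6-trimethylcyclohex-2-en-1-yl]-3-methylpenta-2,4-dienoate | CC1=C[C@H](O[Si](C)(C)C(C)(C)C)CC(C)(C)[C@H]1/C=C/C(C)=C/C(=O)OCC | intermediate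
20 | (2E,4E)-5-[(1R,4R)-4-(tert-butyldimethylsilyloxy)-2,6,6-trimethylcyclohex-2-en-1-yl]-3-methylpenta-2,4-dien-1-ol | CC1=C[C@H](O[Si](C)(C)C(C)(C)C)CC(C)(C)[C@H]1/C=C/C(C)=C/CO | intermediate
21 | (1R,4R)-1-[(1E,3E)-5-bromo-3-methylpenta-1,3-dien-1-yl]-4-(tert-butyldimethylsilyloxy)-2,6,6-trimethylcyclohex-2-ene | CC1=C[C@H](O[Si](C)(C)C(C)(C)C)CC(C)(C)[C@H]1/C=C/C(C)=C/CBr | intermediate
22 | diethyl {(2E,4E)-5-[(1R,4R)-4-(tert-butyldimethylsilyloxy)-2,6,6-trimethylcyclohex-2-en-1-yl]-3-methylpenta-2,4-dien-1-yl}phosphonate | CC1=C[C@H](O[Si](C)(C)C(C)(C)C)CC(C)(C)[C@H]1/C=C/C(C)=C/CP(=O)(OCC)OCC | intermediate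
23 | sodium salt (α-carbanion) of phosphonate 22 | [Na+].CC1=C[C@H](O[Si](C)(C)C(C)(C)C)CC(C)(C)[C@H]1/C=C/C(C)=C/[CH-]P(=O)(OCC)OCC | intermediate
24 | C31 stannane: tributyl{(1E,3E,5E,7E,9E,11E,13E,15E,17E)-18-[(1R,4R)-4-(tert-butyldimethylsilyloxy)-2,6,6-trimethylcyclohex-2-en-1-yl]-3,7,12,16-tetramethyloctadeca-1,3,5,7,9,11,13,15,17-nonaen-1-yl}stannane | CC1=C[C@H](O[Si](C)(C)C(C)(C)C)CC(C)(C)[C@H]1/C=C/C(C)=C/C=C/C(C)=C/C=C/C=C(C)/C=C/C=C(C)/C=C/[Sn](CCCC)(CCCC)CCCC | intermediate
25 | (3S,4R,3'R,6'R)-3'-O-(tert-butyldimethylsilyl)-β,ε-carotene-3,4,3'-triol | CC1=C[C@H](O[Si](C)(C)C(C)(C)C)CC(C)(C)[C@H]1/C=C/C(C)=C/C=C/C(C)=C/C=C/C=C(C)/C=C/C=C(C)/C=C/C1=C(C)[C@@H](O)[C@@H](O)CC1(C)C | intermediate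
26 | (3S,4R,3'R,6'R)-β,ε-carotene-3,4,3'-triol (CNP0191612.1) | CC1=C[C@H](O)CC(C)(C)[C@H]1/C=C/C(C)=C/C=C/C(C)=C/C=C/C=C(C)/C=C/C=C(C)/C=C/C1=C(C)[C@@H](O)[C@@H](O)CC1(C)C | target

**Count and risks**

Total steps: 17. Longest linear sequence: 10 steps (steps 8–17, from α-ionone).

Steps most likely to fail:

1. Step 16. Oxidative addition and transmetalation at the hindered, tetrasubstituted C6 centre may be slow, so that homocoupling or protodestannylation of the C31 stannane and geometric isomerisation of the polyene overtake the cross-coupling. The fallback moves the C6–C7 coupling to the small-fragment stage; it sets out from 5 and 9 (with 22 and 10 as partners) and comes back to the route at 26. Stille coupling of 5 with the small stannane 9 under the conditions of step 16 gives diethyl [(2E,4E)-5-[(3R,4S)-3,4-dihydroxy-2,6,6-trimethylcyclohex-1-en-1-yl]-3-methylpenta-2,4-dien-1-yl]phosphonate F1, which TBSOTf and 2,6-lutidine convert into its bis-silyl ether F2. In parallel the anion of 22 (NaHMDS) is added to an excess of 10 to give the ε-ring C25 aldehyde F3. Horner–Wadsworth–Emmons olefination of the anion of F2 with F3 forms C11=C12 and gives the tris-silyl ether of the target F4, and TBAF/AcOH removes all three silyl groups to give 26.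

2. Step 3. The enzyme may discriminate poorly between the enantiomers (or show the reverse preference), and acyl transfer may reach both hydroxyls. The fallback is a classical resolution that sets out from 4 and comes back at 5. The less hindered C4–OH of 4 is esterified with (S)-O-methylmandelic acid (DCC, DMAP, CH2Cl2, 0 °C), the two diastereomeric monoesters are separated by chromatography or crystallisation, and the (3R,4S)-diol 4-O-[(S)-2-methoxy-2-phenylacetate] F5 is methanolysed (K2CO3, MeOH, 0 °C) to 5.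

3. Step 9. Hydrogen abstraction may lose site selectivity (attack at the doubly allylic C1–H or at the chain methyl), and the triene ester may be over-oxidised. The fallback oxidises before the chain is extended; it sets out from 13 and comes back at 18. α-Ionone is ketalised (1,2-bis(trimethylsilyloxy)ethane, TMSOTf cat., CH2Cl2, −78 °C) to α-ionone ethylene ketal F6. The same allylic oxidation, now on the bare ionone skeleton, gives the 3-oxo ketal F7. CBS reduction as in step 10 and separation of the cis isomer give the (3R,6R)-3-hydroxy ketal F8. Mild deketalisation (PPTS, wet acetone) gives (3R,6R)-3-hydroxy-α-ionone F9, and olefination with 14 (NaH in excess, THF) gives 18.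

**Further compounds**

F1 | step 16 | diethyl [(2E,4E)-5-[(3R,4S)-3,4-dihydroxy-2,6,6-trimethylcyclohex-1-en-1-yl]-3-methylpenta-2,4-dien-1-yl]phosphonate | CCOP(=O)(OCC)C/C=C(C)/C=C/C1=C(C)[C@@H](O)[C@@H](O)CC1(C)C
F2 | step 16 | diethyl [(2E,4E)-5-[(3R,4S)-3,4-bis(tert-butyldimethylsilyloxy)-2,6,6-trimethylcyclohex-1-en-1-yl]-3-methylpenta-2,4-dien-1-yl]phosphonate | CCOP(=O)(OCC)C/C=C(C)/C=C/C1=C(C)[C@@H](O[Si](C)(C)C(C)(C)C)[C@@H](O[Si](C)(C)C(C)(C)C)CC1(C)C
F3 | step 16 | (2E,4E,6E,8E,10E,12E)-13-[(1R,4R)-4-(tert-butyldimethylsilyloxy)-2,6,6-trimethylcyclohex-2-en-1-yl]-2,7,11-trimethyltrideca-2,4,6,8,10,12-hexaenal | CC1=C[C@H](O[Si](C)(C)C(C)(C)C)CC(C)(C)[C@H]1/C=C/C(C)=C/C=C/C(C)=C/C=C/C=C(C)/C=O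
F4 | step 16 | (3S,4R,3'R,6'R)-3,4,3'-tris-O-(tert-butyldimethylsilyl)-β,ε-carotene-3,4,3'-triol | CC1=C[C@H](O[Si](C)(C)C(C)(C)C)CC(C)(C)[C@H]1/C=C/C(C)=C/C=C/C(C)=C/C=C/C=C(C)/C=C/C=C(C)/C=C/C1=C(C)[C@@H](O[Si](C)(C)C(C)(C)C)[C@@H](O[Si](C)(C)C(C)(C)C)CC1(C)C
F5 | step 3 | (3R,4S)-3-hydroxy-4-[(S)-2-methoxy-2-phenylacetoxy]-2,6,6-trimethylcyclohex-1-en-1-yl trifluoromethanesulfonate | FC(F)(F)S(=O)(=O)OC1=C(C)[C@@H](O)[C@@H](OC(=O)[C@@H](OC)c2ccccc2)CC1(C)C
F6 | step 9 | 2-methyl-2-[(E)-2-(2,6,6-trimethylcyclohex-2-en-1-yl)ethenyl]-1,3-dioxolane (racemic) | CC1=CCCC(C)(C)C1/C=C/C1(C)OCCO1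
F7 | step 9 | 3,5,5-trimethyl-4-[(E)-2-(2-methyl-1,3-dioxolan-2-yl)ethenyl]cyclohex-2-en-1-one (racemic) | CC1=CC(=O)CC(C)(C)C1/C=C/C1(C)OCCO1
F8 | step 9 | (1R,4R)-3,5,5-trimethyl-4-[(E)-2-(2-methyl-1,3-dioxolan-2-yl)ethenyl]cyclohex-2-en-1-ol | CC1=C[C@H](O)CC(C)(C)[C@H]1/C=C/C1(C)OCCO1
F9 | step 9 | (3R,6R)-3-hydroxy-α-ionone, (E)-4-[(1R,4R)-4-hydroxy-2,6,6-trimethylcyclohex-2-en-1-yl]but-3-en-2-one | CC1=C[C@H](O)CC(C)(C)[C@H]1/C=C/C(C)=O
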